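(The runs come from a simulation for substances that don't exist; scatter was added.)

Count the coupling partner.

| flask | substrate | coupling partner | remark | time |
|---|---|---|---|---|
| amber | 0.67 M | 2 M | run made earlier |  |
| red | 2 M | 2 M | run made earlier |  |
| elm | 1.0 M | 2.00 M |  | 2.5 min |
| larch | 1.0 M | 0.500 M |  | 2.5 min |

| run | time / s | double product / % | first product / % |
|---|---|---|---|
| amber | 10.0 | 17.3 | 48.4 |
| amber | 25.0 | 31.2 | 58.4 |
| amber | 50.0 | 39.5 | 59.7 |
| red | 10.0 | 8.7 | 40.0 |
| red | 25.0 | 15.1 | 48.6 |
| red | 50.0 | 17.6 | 50.5 |

(scatter of a reading: 0.5 percentage points)

1. which of these holds the largest part of the substrate at the end of elm (first product / other mono adduct / double product / substrate)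
2. which of these holds the largest part of the substrate at the end of larch (first product / other mono adduct / double product / substrate)
3. final double product in elm, as a percentage of the substrate charged

Each first product holds one partner and each double product two, and amber's last reading accounts for nearly all of its substrate. That reading gives 1.40 equivalents of partner per equivalent of substrate; this number, the partner demand, is what we carry.

Now we draw elm's partner curve, as a fraction of its charge. Elm charges the same partner as amber, and amber's first reading, rescaled, puts the fall in the first 10.0 s at about 41.5%, before counting the partner held by other mono adduct, which the readings do not show. We place the knee by the unfinished part, neither first nor double product, which in amber reads 34.3% and then 10.4% at its first two readings, so its half-life in amber reads about 8.71 s.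

Elm's charge exceeds amber's demand, so, taking that demand over to elm, we expect a shoulder with 30.1% of the partner left, double product near 40.0% and first product near 60.0%, with no crossing by the end of elm. We commit to first product for elm. Larch's partner is the limiting reagent, and each substrate reacted takes at least one partner, so at least 50.0% stays substrate.

The forecast named double product for elm and substrate for larch, with 56% double product (47% to 64%), holding that “about 40% of the first product converts”.

The flask gives first product in elm at 58.1%, crystals counted, double product 41.6%, partner left 29%; larch gives substrate at 55.2%.

    substrate + coupling partner → other mono adduct (k = 0.0330 M⁻¹ s⁻¹)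
    coupling partner + other mono adduct → double product (k = 0.0900 M⁻¹ s⁻¹)
    crystals ⇌ first product, rate k3*(cs3 - [first product]) while solid is left; crystals form when [first product] > cs3 (solubility = 24.0 mM, k = 19.0 s⁻¹)
    coupling partner + first product → double product (k = 0.0200 M⁻¹ s⁻¹)
    coupling partner → decomposition product (k = 2.50 × 10⁻⁵ s⁻¹)
    substrate + coupling partner ⇌ first product (K = 11.0 M⁻¹, k = 0.0590 M⁻¹ s⁻¹)

Elm has not come to rest at 2.50 min. Its demand, first product plus twice double product, stands at 1.41 there, but at 25.0 min it reaches 1.73, with double product at 73.5%, first product, crystals counted, at 25.8%, and partner at 12.7%. The shoulder is a slow slope.

In the same flask as elm with 1.7 M of substrate, the 1.18 equiv of partner fall short of amber's demand, and a first reckoning, which counts no partner in other mono adduct, gives about 15.9% unfinished, as substrate or other mono adduct. That flask ends with 9.2% substrate and 7.70% other mono adduct, 16.9% together, and partner at 0.55%.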